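**Plan**
- Retrosynthesis: the O–CH3 bond at C5 is cut first (chelated phenol masked as its methyl ether), then C4–C4a (ring C opened to an acyclic β-aryloxy amide), then O1–C2 (phenol plus benzylic carbinol), then C8–prenyl (O→C shift on a symmetric phenol).
- Forward: ring A is completed first (prenyl onto 3,5-dimethoxyphenol by Tsuji–Trost etherification and aromatic Claisen rearrangement), the C3 chain is hung on O1, and ring C is closed last through C4–C4a by attack of ring A on the Tf2O-activated amide; demethylation at O5 ends the route.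
- Enabling feature: C4a is the only free carbon ortho to O1 and lies ortho/para to all three oxygens of ring A (O1, O at C5, O at C7), while C8 carries the prenyl group. Ring C can therefore close at one site only, onto a non-acidic acyl equivalent that spares the ionisable benzylic C2–O1 bond.
- Stereochemistry: C2 comes from asymmetric transfer hydrogenation of a β-keto ester to the (R)-carbinol, inverted to (S) in the Mitsunobu etherification; no later step makes or breaks a bond at C2.

Key step: step 6

Remark: carbonate 2 is taken as a purchasable reagent (it is the Boc derivative of 2-methylbut-3-en-2-ol).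

**Step 1**
Reactants: 1 3,5-dimethoxyphenol; 2 tert-butyl 2-methylbut-3-en-2-yl carbonate
Product: 3 1,3-dimethoxy-5-[(2-methylbut-3-en-2-yl)oxy]benzene
Conditions: Pd(PPh3)4 (2 mol %), THF, 0 → 23 °C
Reagents that add atoms: none
Why: Tsuji–Trost O-allylation, in which zerovalent palladium ionises the tertiary carbonate (CO2 and tert-butoxide leave, the latter deprotonating 1) and the phenoxide attacks the more substituted allyl terminus under kinetic control, the established way to aryl 1,1-dimethylallyl ethers.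

**Step 2**
Reactants: 3 1,3-dimethoxy-5-[(2-methylbut-3-en-2-yl)oxy]benzene
Product: 5 3,5-dimethoxy-2-(3-methylbut-2-en-1-yl)phenol, via ortho-dienone 4 (not isolated)
Conditions: PhNEt2, 130 °C
Reagents that add atoms: none
Why: Aromatic Claisen rearrangement ([3,3]) should deliver the allyl terminus to an ortho carbon as a normal prenyl group, after which dienone 4 enolises; the two ortho positions of the symmetric ether are equivalent, so only one C-prenyl phenol can arise.

**Step 3**
Reactants: 6 ethyl 3-(4-methoxyphenyl)-3-oxopropanoate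
Product: 7 ethyl (3R)-3-hydroxy-3-(4-methoxyphenyl)propanoate
Conditions: RuCl[(R,R)-TsDPEN](p-cymene) (1 mol %), HCO2H/Et3N (5:2), 40 °C
Reagents that add atoms: none
Why: Noyori–Ikariya asymmetric transfer hydrogenation of an aryl ketone, in which the (R,R)-TsDPEN ligand should direct hydride to the face that gives the (R)-benzylic carbinol, as for acetophenone-type substrates, with the ester untouched.

**Step 4**
Reactants: 7 ethyl (3R)-3-hydroxy-3-(4-methoxyphenyl)propanoate
Product: 8 (3R)-3-hydroxy-3-(4-methoxyphenyl)-N,N-dimethylpropanamide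
Conditions: Me2NH (2 M in MeOH, excess), sealed tube, 50 °C
Reagents that add atoms: dimethylamine, CNC
Why: Aminolysis of a β-hydroxy ester (assisted by the neighbouring hydroxyl) should give the tertiary amide without touching the carbinol centre.

**Step 5**
Reactants: 5 3,5-dimethoxy-2-(3-methylbut-2-en-1-yl)phenol; 8 (3R)-3-hydroxy-3-(4-methoxyphenyl)-N,N-dimethylpropanamide
Product: 9 (3S)-3-[3,5-dimethoxy-2-(3-methylbut-2-en-1-yl)phenoxy]-3-(4-methoxyphenyl)-N,N-dimethylpropanamide
Conditions: PPh3, DIAD, PhMe, −20 → 0 °C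
Reagents that add atoms: none
Why: Mitsunobu etherification, in which the phenol displaces the oxyphosphonium group in an SN2 step with inversion and so turns the (R)-carbinol into the (S)-aryl ether that becomes C2, while the amide (less acidic α-hydrogens than an ester), the non-polar solvent and the low temperature should hold back elimination and ionisation.

**Step 6**
Reactants: 9 (3S)-3-[3,5-dimethoxy-2-(3-methylbut-2-en-1-yl)phenoxy]-3-(4-methoxyphenyl)-N,N-dimethylpropanamide
Product: 12 (2S)-5,7-dimethoxy-2-(4-methoxyphenyl)-8-(3-methylbut-2-en-1-yl)-2,3-dihydro-4H-chromen-4-one, via O-triflyliminium triflate 10 (not isolated), via cyclic iminium triflate 11 (not isolated)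
Conditions: Tf2O (1.1 equiv), 2,6-di-tert-butyl-4-methylpyridine (2.5 equiv), CH2Cl2, −78 → −20 °C; then sat. aq. NaHCO3, THF, 0 → 23 °C
Reagents that add atoms: water, O
Why: Tf2O should sulfonylate the amide oxygen, the most nucleophilic site of 9, to give O-triflyliminium ion 10, whose carbon (the future C4) is attacked by C4a of ring A; triflate leaves, the hindered pyridine takes the ring proton to give iminium salt 11, and bicarbonate hydrolysis exchanges the dimethylamino group for the carbonyl oxygen. The closest known reaction type is the intramolecular Vilsmeier–Haack (Friedel–Crafts-type) acylation of electron-rich arenes by Tf2O-activated tertiary amides, the carbon counterpart of the Bischler–Napieralski closure. Ring C closes in the 6-exo-trig mode, the C=N bond staying outside the new ring O1–C2–C3–C4–C4a–C8a. No stereocentre is formed, and C2 should be carried through from step 5 because the buffered, cold medium holds neither free strong acid nor a base able to ionise or eliminate across the C2–O1 bond. The selectivity needed is for C4a over every other nucleophilic carbon: C8 is blocked by the prenyl group, C6 is para to O1 and out of reach of the tether, the anisyl ring could only close a five-membered ring through a carbon meta to its methoxy group, and the prenyl alkene could only close a medium ring.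

**Step 7**
Reactants: 12 (2S)-5,7-dimethoxy-2-(4-methoxyphenyl)-8-(3-methylbut-2-en-1-yl)-2,3-dihydro-4H-chromen-4-one
Product: 14 flowerine [(2S)-5-hydroxy-7-methoxy-2-(4-methoxyphenyl)-8-(3-methylbut-2-en-1-yl)-2,3-dihydro-4H-chromen-4-one], via dichloroboryl ether 13 (not isolated)
Conditions: BCl3 (1.5 equiv), CH2Cl2, −78 → −20 °C; then aq. NaHCO3, 0 °C
Reagents that add atoms: none
Why: Chelation-controlled ether cleavage, in which BCl3 binds the C4 carbonyl and the peri methoxy oxygen at C5 in a six-membered chelate, chloride removes that methyl group only, and hydrolysis of boron ether 13 frees the hydrogen-bonded phenol, the standard selective C5 demethylation of 5-methoxyflavanones, which forms or breaks no bond at C2.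

**Compound list**
1 | 3,5-dimethoxyphenol | COc1cc(O)cc(OC)c1 | starting material
2 | tert-butyl 2-methylbut-3-en-2-yl carbonate | C=CC(C)(C)OC(=O)OC(C)(C)C | starting material
3 | 1,3-dimethoxy-5-[(2-methylbut-3-en-2-yl)oxy]benzene | COc1cc(OC)cc(OC(C)(C)C=C)c1 | intermediate
4 | 3,5-dimethoxy-6-(3-methylbut-2-en-1-yl)cyclohexa-2,4-dien-1-one (ortho-dienone, not isolated) | O=C1C=C(OC)C=C(OC)C1CC=C(C)C | intermediate
5 | 3,5-dimethoxy-2-(3-methylbut-2-en-1-yl)phenol | COc1cc(O)c(CC=C(C)C)c(OC)c1 | intermediate
6 | ethyl 3-(4-methoxyphenyl)-3-oxopropanoate | CCOC(=O)CC(=O)c1ccc(OC)cc1 | starting material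
7 | ethyl (3R)-3-hydroxy-3-(4-methoxyphenyl)propanoate | CCOC(=O)C[C@@H](O)c1ccc(OC)cc1 | intermediate
8 | (3R)-3-hydroxy-3-(4-methoxyphenyl)-N,N-dimethylpropanamide | CN(C)C(=O)C[C@@H](O)c1ccc(OC)cc1 | intermediate
9 | (3S)-3-[3,5-dimethoxy-2-(3-methylbut-2-en-1-yl)phenoxy]-3-(4-methoxyphenyl)-N,N-dimethylpropanamide | COc1ccc([C@H](CC(=O)N(C)C)Oc2cc(OC)cc(OC)c2CC=C(C)C)cc1 | intermediate
10 | (3S)-3-[3,5-dimethoxy-2-(3-methylbut-2-en-1-yl)phenoxy]-3-(4-methoxyphenyl)-N,N-dimethyl-1-[(trifluoromethanesulfonyl)oxy]propan-1-iminium trifluoromethanesulfonate (not isolated) | COc1ccc([C@H](CC(OS(=O)(=O)C(F)(F)F)=[N+](C)C)Oc2cc(OC)cc(OC)c2CC=C(C)C)cc1.[O-]S(=O)(=O)C(F)(F)F | intermediate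
11 | (2S)-5,7-dimethoxy-2-(4-methoxyphenyl)-N,N-dimethyl-8-(3-methylbut-2-en-1-yl)-2,3-dihydro-4H-chromen-4-iminium trifluoromethanesulfonate (not isolated) | COc1ccc([C@@H]2CC(=[N+](C)C)c3c(OC)cc(OC)c(CC=C(C)C)c3O2)cc1.[O-]S(=O)(=O)C(F)(F)F | intermediate
12 | (2S)-5,7-dimethoxy-2-(4-methoxyphenyl)-8-(3-methylbut-2-en-1-yl)-2,3-dihydro-4H-chromen-4-one | COc1ccc([C@@H]2CC(=O)c3c(OC)cc(OC)c(CC=C(C)C)c3O2)cc1 | intermediate
13 | (2S)-5-[(dichloroboranyl)oxy]-7-methoxy-2-(4-methoxyphenyl)-8-(3-methylbut-2-en-1-yl)-2,3-dihydro-4H-chromen-4-one (boron chelated to the C4 carbonyl, not isolated) | COc1ccc([C@@H]2CC(=O)c3c(OB(Cl)Cl)cc(OC)c(CC=C(C)C)c3O2)cc1 | intermediate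
14 | flowerine, (2S)-5-hydroxy-7-methoxy-2-(4-methoxyphenyl)-8-(3-methylbut-2-en-1-yl)-2,3-dihydro-4H-chromen-4-one | COc1ccc([C@@H]2CC(=O)c3c(O)cc(OC)c(CC=C(C)C)c3O2)cc1 | target

**Total step count:** 7
**Longest linear sequence:** 5 steps (1 → 3 → 5 → 9 → 12 → 14; the branch 6 → 7 → 8 → 9 → 12 → 14 is equally long)

**Steps most likely to fail**

Step 5. The p-anisyl-stabilised oxyphosphonium intermediate may ionise (erosion of enantiopurity), or it may eliminate towards the cinnamamide instead of being displaced. The fallback sets out from 5, returns to the route at 9, and makes the C2–O1 bond without inversion at a carbinol.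
- (E)-3-(4-Methoxyphenyl)prop-2-en-1-ol and methyl chloroformate (pyridine, CH2Cl2) would give methyl (2E)-3-(4-methoxyphenyl)prop-2-en-1-yl carbonate F1.
- The sodium salt of 5 (NaH, THF) and F1, with [Ir(cod)Cl]2 and a binaphthol-derived phosphoramidite ligand (the enantiomer that leads to the (S) ether), should give the branched ether 1,5-dimethoxy-3-{[(1S)-1-(4-methoxyphenyl)prop-2-en-1-yl]oxy}-2-(3-methylbut-2-en-1-yl)benzene F2 by asymmetric allylic etherification.
- 9-BBN in THF followed by NaBO3, which should take the terminal vinyl group in preference to the trisubstituted prenyl alkene, would give (3S)-3-[3,5-dimethoxy-2-(3-methylbut-2-en-1-yl)phenoxy]-3-(4-methoxyphenyl)propan-1-ol F3.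
- TEMPO/PhI(OAc)2 in MeCN–H2O would give (3S)-3-[3,5-dimethoxy-2-(3-methylbut-2-en-1-yl)phenoxy]-3-(4-methoxyphenyl)propanoic acid F4.
- Coupling of F4 with Me2NH·HCl (EDC·HCl, HOBt, iPr2NEt) would give amide 9.

Step 6. The C2–O1 bond may open in the activated species, by ionisation of the benzylic ether or by retro-oxa-Michael opening through the enamine form of the cyclised iminium salt (loss of enantiopurity or of the phenol), and hydrolysis of the stabilised iminium salt may be incomplete. The fallback sets out from 5 and 7, returns at 12, and inverts the order of the two ring-C bonds: C4–C4a is made by intermolecular acyl substitution with an aryllithium, and the ring is closed through O1–C2.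
- MOMCl/iPr2NEt on 5 would give 1,5-dimethoxy-3-(methoxymethoxy)-2-(3-methylbut-2-en-1-yl)benzene F5.
- MeNHOMe·HCl/iPrMgCl on 7 would give (3R)-3-hydroxy-N-methoxy-3-(4-methoxyphenyl)-N-methylpropanamide F6.
- F5 should be lithiated by n-BuLi (THF, 0 °C) at the ring carbon between the methoxymethoxy and methoxy groups. Addition at −78 °C to F6, whose hydroxyl is masked in the flask as the chloromagnesium alkoxide (iPrMgCl), would give (3R)-1-[4,6-dimethoxy-2-(methoxymethoxy)-3-(3-methylbut-2-en-1-yl)phenyl]-3-hydroxy-3-(4-methoxyphenyl)propan-1-one F7.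
- MgBr2·OEt2 (CH2Cl2/Et2O), a chelation-assisted and non-protic cleavage of the ortho-acyl methoxymethyl ether, would give (3R)-3-hydroxy-1-[2-hydroxy-4,6-dimethoxy-3-(3-methylbut-2-en-1-yl)phenyl]-3-(4-methoxyphenyl)propan-1-one F8.
- Intramolecular Mitsunobu etherification of F8 (PPh3, DIAD, PhMe) should close ring C with inversion to give 12.

Step 7. The prenyl side chain may be hydrochlorinated or cyclised under the boron Lewis acid, the C2–O1 bond may open under Lewis-acid activation of the chelated carbonyl (erosion of enantiopurity), and a second methyl ether may be cleaved. The fallback sets out from 1 and 8 and returns at 14; demethylation is done before any prenyl group is present, on the prenyl-free flavanone, and the prenyl group enters last by O→C transposition.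
- Mitsunobu etherification of 1 with 8 (PPh3, DIAD) would give (3S)-3-(3,5-dimethoxyphenoxy)-3-(4-methoxyphenyl)-N,N-dimethylpropanamide F9.
- Cyclisation as in step 6 (Tf2O, 2,6-di-tert-butyl-4-methylpyridine; aq. NaHCO3), onto either of the two equivalent ortho carbons, would give (2S)-5,7-dimethoxy-2-(4-methoxyphenyl)-2,3-dihydro-4H-chromen-4-one F10.
- BCl3 (CH2Cl2, −78 °C) would give (2S)-5-hydroxy-7-methoxy-2-(4-methoxyphenyl)-2,3-dihydro-4H-chromen-4-one F11.
- Mitsunobu O-alkylation with 3-methylbut-2-en-1-ol (PPh3, DIAD) would give (2S)-7-methoxy-2-(4-methoxyphenyl)-5-[(3-methylbut-2-en-1-yl)oxy]-2,3-dihydro-4H-chromen-4-one F12.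
- Eu(fod)3 in CHCl3 at 60 °C should then move the allyl unit by two consecutive [3,3] shifts (O at C5 → C6 → C8, Claisen then Cope) and so give 14 with the C5 hydroxyl free.

**Further compounds**
F1 | step 5 | methyl (2E)-3-(4-methoxyphenyl)prop-2-en-1-yl carbonate | COC(=O)OC/C=C/c1ccc(OC)cc1
F2 | step 5 | 1,5-dimethoxy-3-{[(1S)-1-(4-methoxyphenyl)prop-2-en-1-yl]oxy}-2-(3-methylbut-2-en-1-yl)benzene | COc1ccc([C@H](C=C)Oc2cc(OC)cc(OC)c2CC=C(C)C)cc1
F3 | step 5 | (3S)-3-[3,5-dimethoxy-2-(3-methylbut-2-en-1-yl)phenoxy]-3-(4-methoxyphenyl)propan-1-ol | COc1ccc([C@H](CCO)Oc2cc(OC)cc(OC)c2CC=C(C)C)cc1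
F4 | step 5 | (3S)-3-[3,5-dimethoxy-2-(3-methylbut-2-en-1-yl)phenoxy]-3-(4-methoxyphenyl)propanoic acid | COc1ccc([C@H](CC(=O)O)Oc2cc(OC)cc(OC)c2CC=C(C)C)cc1
F5 | step 6 | 1,5-dimethoxy-3-(methoxymethoxy)-2-(3-methylbut-2-en-1-yl)benzene | COCOc1cc(OC)cc(OC)c1CC=C(C)C
F6 | step 6 | (3R)-3-hydroxy-N-methoxy-3-(4-methoxyphenyl)-N-methylpropanamide | CON(C)C(=O)C[C@@H](O)c1ccc(OC)cc1
F7 | step 6 | (3R)-1-[4,6-dimethoxy-2-(methoxymethoxy)-3-(3-methylbut-2-en-1-yl)phenyl]-3-hydroxy-3-(4-methoxyphenyl)propan-1-one | COCOc1c(CC=C(C)C)c(OC)cc(OC)c1C(=O)C[C@@H](O)c1ccc(OC)cc1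
F8 | step 6 | (3R)-3-hydroxy-1-[2-hydroxy-4,6-dimethoxy-3-(3-methylbut-2-en-1-yl)phenyl]-3-(4-methoxyphenyl)propan-1-one | Oc1c(CC=C(C)C)c(OC)cc(OC)c1C(=O)C[C@@H](O)c1ccc(OC)cc1
F9 | step 7 | (3S)-3-(3,5-dimethoxyphenoxy)-3-(4-methoxyphenyl)-N,N-dimethylpropanamide | COc1ccc([C@H](CC(=O)N(C)C)Oc2cc(OC)cc(OC)c2)cc1
F10 | step 7 | (2S)-5,7-dimethoxy-2-(4-methoxyphenyl)-2,3-dihydro-4H-chromen-4-one | COc1ccc([C@@H]2CC(=O)c3c(OC)cc(OC)cc3O2)cc1
F11 | step 7 | (2S)-5-hydroxy-7-methoxy-2-(4-methoxyphenyl)-2,3-dihydro-4H-chromen-4-one | COc1ccc([C@@H]2CC(=O)c3c(O)cc(OC)cc3O2)cc1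
F12 | step 7 | (2S)-7-methoxy-2-(4-methoxyphenyl)-5-[(3-methylbut-2-en-1-yl)oxy]-2,3-dihydro-4H-chromen-4-one | COc1ccc([C@@H]2CC(=O)c3c(OCC=C(C)C)cc(OC)cc3O2)cc1
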